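**Remark (assumptions).** Flavonoid numbering is used. Unit 1 is the 5‑hydroxy‑7‑methoxy half, unit 2 the 5,7‑dihydroxy half. The target is achiral. The sp3 centres that appear on the way (in 8–10 and 24) form as racemates or diastereomer mixtures and are removed later, so they are left undefined. Dimethyldioxirane (DMDO) is taken as a preformed acetone solution.

## The problem

Target 26 is a biflavonol in which two 3‑hydroxyflavone units are joined by one diaryl ether. O4' of ring B of unit 1 is bonded to C4' of ring B of unit 2, and each of these carbons has an oxygen neighbour (3'‑OH in unit 1, 3'‑OMe in unit 2). There is no stereocentre, so the task is connectivity and telling near‑identical groups apart. The ether lies between two electron‑rich, ortho‑oxygenated rings, an unfavourable case for SNAr or copper‑mediated coupling. The halves differ only at O7 (methyl against hydrogen) and at the ring B oxygen (hydrogen against methyl). The two pyranones must therefore grow from two ring B carbons that are revealed at different times and meet two different ring A ketones. Six hydroxyls must end free while two aryl methyl ethers stay, which rules out a closing Lewis acid demethylation. Free 3‑hydroxy‑4‑pyranones are sensitive to base and air, and the pyranone ring opens with hot alkali, so the phenols are carried as benzyl ethers and freed last by hydrogenolysis. The enabling feature is ring B of unit 1: C1' bears carbon, C3' a hydroxyl and C4' the aryloxy group. C3' and C4' map onto the carbonyl and α‑carbon of an aryloxyacetone, C2' onto its methyl group, C1' onto the keto carbon of an α‑keto ester, and C5'/C6' onto a vinyl group. Ring B can thus be built around an ether oxygen installed by SN2 alkylation and aromatised afterwards.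

## Retrosynthesis

**26 from 25.** Four O–benzyl bonds are cut. All phenols that must end free (O5 and O3' of unit 1, O5 and O7 of unit 2) are benzyl ethers in 25, and the two 3‑hydroxyls are already free. Hydrogenolysis leaves the two methyl ethers and the diaryl ether alone. A methyl/selective‑demethylation scheme was set aside because O7 of unit 1 and O3' of unit 2 must stay methylated.

**25 from 23.** Both C3–O bonds are cut, giving bis‑flavone 23; the forward reaction runs through bis‑epoxide 24. The direct alkaline peroxide route from a chalcone was not chosen because 6'‑alkoxy‑2'‑hydroxychalcones tend to divert to aurones. Splitting the oxidation into ring closure and a separate C3 hydroxylation costs one step, and that step serves both units at once.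

**23 from 22.** Both O1–C2 bonds are cut, giving the unsymmetrical bis‑chalcone 22. The forward reaction is an oxidative cyclisation of two 2'‑hydroxychalcones in one flask, which has to leave aryl benzyl ethers intact.

**22 from 19 and 21; 19 from 18; 18 from 15 and 17.** The two Cα=Cβ bonds are cut by Claisen–Schmidt disconnection. Because ketones 21 (7‑OMe series) and 17 (7‑OBn series) differ, the two aldehydes must appear in turn. In 15 one is free and the other is held as a benzylic alcohol, which needs no protecting group and is released by MnO2 (18 to 19). Ketones 17 and 21 are one benzylation away from commercial 16 and 20.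

**15 from 13; 13 from 12.** The C–CHO bond on ring B of unit 2 is cut back to an aryl bromide (via 14), and the hydroxymethyl group to an ethyl ester. Ester and bromide are orthogonal handles: the ester is reduced while the bromide is inert, and the resulting alkoxide tolerates the bromine–lithium exchange.

**12 from 11; 11 from 10.** The benzyl ether is cut, then the arene is taken back to cyclohexenone 10 by adding H2 across C5'–C6'. The forward dehydrogenation is driven by aromaticity and erases the only stereocentre.

**10 from 3 and 7 (key disconnection).** Bonds C4'–C5' and C2'–C1' are cut, giving aryloxyacetone 3 and vinyl keto ester 7 (forward via 8 and 9). Against a cut at the aryl–O bond, this replaces a hindered aryl etherification by an SN2 reaction and a Robinson annulation. It also delivers the free 3'‑OH next to the ether and a carboxyl at C1' in the right places without any directing step. The forward reaction must form the first C–C bond on the oxygen‑bearing side of the ketone.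

**3 from 1 and 2; 7 from 4 and 5.** The ether C–O bond of 3 is cut to 4‑bromo‑2‑methoxyphenol 1 and chloroacetone 2. The vinyl–carbonyl bond of 7 is cut to diethyl oxalate 4 and vinylmagnesium bromide 5 (via 6).

## Roads not taken

**Alternative 1:** The cut is C2=C3 of the unit 1 pyranone. Phosphorane A1, a phenacylidene ylide on ring A whose neighbouring phenol is acylated by the ring B acid carrying the finished, benzylated unit 2, would close by intramolecular Wittig reaction on the ester carbonyl to flavone A2, the phosphorus leaving as its oxide.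
- Merits: the closure is neutral and non‑oxidative, so benzyl ethers and the finished unit 2 are under no threat; this is milder than the iodine/DMSO step of the chosen plan. The union of ring A and ring B by acylation is convergent.
- Weak points: A2 still lacks O3, so the same late hydroxylation is needed. The acid component already contains the diaryl ether and all of unit 2, so the ether must be made by a conventional aryl etherification, and the two pyranones are built in two separate campaigns. The ylide needs side‑chain bromination and phosphonium formation on a hindered, chelated ketone.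
- Comparison: the chosen plan sets against the milder closure a single pair of operations for both pyranones and an ether oxygen installed at sp3 carbon.

**Alternative 2:** The cut is C3–C4 of unit 2. Dialdehyde A3 would undergo an intramolecular crossed benzoin reaction under a triazolium‑derived carbene to 3‑hydroxychroman‑4‑one A4.
- Merits: the ring closure is catalytic and mild, O3 arrives with the ring (no dioxirane step for this unit), and a bromide is kept for unit 1. In these respects it is better than the chosen plan.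
- Weak points: A3 is an α‑aryl‑α‑aryloxy acetaldehyde, easily enolised and prone to self‑condensation, and its preparation needs O‑alkylation of a hindered salicylaldehyde with a secondary benzylic electrophile plus redox adjustment. The acyl anion must form on the electron‑rich, doubly ortho‑substituted aromatic aldehyde and not on the aliphatic one, or the regioisomeric ketol results. A4 must still be dehydrogenated to the flavonol. The diaryl ether must exist before the key step.
- Comparison: the chosen plan answers with stable aromatic aldehydes and condensations whose regiochemistry is not in question.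

**Alternative 3:** Four bonds of ring A of unit 1 are cut (C8a–C8, C8–C7, C6–C5, C5–C4a). Diazoketone A5 would undergo Wolff rearrangement to a vinylketene that adds methoxyacetylene A6; ring opening and 6π closure would give phenol A7.
- Merits: the benzannulation places the free 5‑OH (from the ketene carbon) and the 7‑OMe (from the alkyne) regiospecifically with no protecting group on ring A, and O3 is already present as a benzyl ether. On these two counts it is better than the chosen plan.
- Weak points: it constructs the one ring that can be bought as a phloroacetophenone derivative. A5 requires de novo synthesis of a fully substituted 4‑pyranone‑2‑carboxylic acid that already carries ring B and the ether. A6 is volatile and unstable. The 4‑pyranone chromophore competes for light in a photochemical Wolff step. The diaryl ether and all of unit 2 remain to be solved (the dioxolane is only a handle).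
- Comparison: the chosen plan answers the regiochemical elegance with a one‑step monobenzylation of the symmetrical ketone 20 and spends its key step on the hindered ether and ring B.

Key step: step 3

## Route

Step 1
Reactants: 1 4‑bromo‑2‑methoxyphenol; 2 chloroacetone
Product: 3 1‑(4‑bromo‑2‑methoxyphenoxy)propan‑2‑one
Conditions: K2CO3, KI (cat.), acetone, reflux
Reagents that add atoms: none
Why: Williamson ether synthesis; the phenoxide displaces the activated α‑halo ketone halide by SN2, with iodide as nucleophilic catalyst.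

Step 2
Reactants: 4 diethyl oxalate; 5 vinylmagnesium bromide
Product: 7 ethyl 2‑oxobut‑3‑enoate, via magnesium hemiketal alkoxide 6 (not isolated)
Conditions: 4 (2 equiv), Et2O/THF, −78 °C, slow addition of 5; 1 M HCl at −78 °C; cold crude solution used at once
Reagents that add atoms: none
Why: Mono‑addition of a Grignard reagent to an oxalate diester; the tetrahedral adduct 6 persists at low temperature and collapses to the ketone only on quench, which prevents a second addition. The enone is labile and is not stored.

Step 3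
Reactants: 3 1‑(4‑bromo‑2‑methoxyphenoxy)propan‑2‑one; 7 ethyl 2‑oxobut‑3‑enoate
Product: 10 racemic ethyl 4‑(4‑bromo‑2‑methoxyphenoxy)‑3‑oxocyclohex‑1‑ene‑1‑carboxylate, via Michael adduct 8 (not isolated), via cyclic aldol 9 (not isolated)
Conditions: pyrrolidine (20 mol%), PhCO2H (20 mol%), toluene, 0 °C → rt, 7 added slowly; then p‑TsOH·H2O (10 mol%), 60 °C
Reagents that add atoms: none
Why: Pyrrolidine condenses with 3 to an enamine, and the regioisomer on the aryloxy‑bearing carbon is favoured because the α‑oxygen acidifies that C–H and conjugates with the enamine, as in enamine reactions of hydroxyacetone and alkoxyacetones. This enamine adds to the terminal carbon of 7 (bond C4'–C5'), directly or through a hetero‑Diels–Alder aminal that hydrolyses to the same 1,5‑dicarbonyl 8. In 8 the only α‑position that can reach a carbonyl through a six‑membered transition state is the methyl group, whose enamine attacks the strongly electrophilic keto carbonyl of the α‑keto ester (bond C2'–C1') in a 6‑(enolendo)‑exo‑trig aldol closure to give 9. Acid‑assisted E1cB loss of water then gives the conjugated enone ester 10. The closest known reaction type is the amine‑catalysed Robinson annulation (Michael addition, then aldol condensation) of ketones with β,γ‑unsaturated α‑keto esters. The centre at C4' in 8–10 and the carbinol centre in 9 arise without control and are erased by dehydration and the later aromatisation, so no controlling element is needed. The selectivity that matters is the site of the first C–C bond, since the methyl‑side adduct would close to the 2‑aryloxy isomer; the oxygen substituent together with equilibrating conditions (carboxylic acid cocatalyst) is relied on to prevent this. Slow addition of 7 keeps its concentration low and limits its polymerisation and dimerisation.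

Step 4
Reactants: 10 racemic ethyl 4‑(4‑bromo‑2‑methoxyphenoxy)‑3‑oxocyclohex‑1‑ene‑1‑carboxylate
Product: 11 ethyl 4‑(4‑bromo‑2‑methoxyphenoxy)‑3‑hydroxybenzoate
Conditions: I2 (20 mol%), DMSO, 90 °C; aq. Na2S2O3
Reagents that add atoms: none
Why: Iodine‑catalysed dehydrogenative aromatisation of a cyclohexenone; α‑iodination and loss of HI give a dienone that tautomerises to the phenol, and DMSO reoxidises HI to iodine. The C4' stereocentre disappears.

Step 5
Reactants: 11 ethyl 4‑(4‑bromo‑2‑methoxyphenoxy)‑3‑hydroxybenzoate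
Product: 12 ethyl 3‑(benzyloxy)‑4‑(4‑bromo‑2‑methoxyphenoxy)benzoate
Conditions: BnBr, K2CO3, DMF, rt
Reagents that add atoms: benzyl bromide, BrCc1ccccc1
Why: Williamson O‑benzylation of a phenol; ester, aryl bromide and diaryl ether are inert.

Step 6
Reactants: 12 ethyl 3‑(benzyloxy)‑4‑(4‑bromo‑2‑methoxyphenoxy)benzoate
Product: 13 [3‑(benzyloxy)‑4‑(4‑bromo‑2‑methoxyphenoxy)phenyl]methanol
Conditions: i‑Bu2AlH (2.5 equiv), CH2Cl2, −78 → 0 °C; aq. potassium sodium tartrate
Reagents that add atoms: none
Why: Hydride reduction of an aryl ester to the benzylic alcohol; the aryl bromide and benzyl ether do not react. The alcohol is the masked aldehyde of unit 1.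

Step 7
Reactants: 13 [3‑(benzyloxy)‑4‑(4‑bromo‑2‑methoxyphenoxy)phenyl]methanol
Product: 15 4‑[2‑(benzyloxy)‑4‑(hydroxymethyl)phenoxy]‑3‑methoxybenzaldehyde, via dilithio alkoxide aryllithium 14 (not isolated)
Conditions: n‑BuLi (2.2 equiv), THF, −78 °C; DMF, −78 → 0 °C; 1 M HCl
Reagents that add atoms: N,N‑dimethylformamide, CN(C)C=O
Why: The first equivalent deprotonates the alcohol and the second performs bromine–lithium exchange; the aryllithium is formylated by DMF (Bouveault‑type) and the lithium alkoxide protects the alcohol in situ.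

Step 8
Reactants: 16 2',4',6'‑trihydroxyacetophenone
Product: 17 1‑[2,4‑bis(benzyloxy)‑6‑hydroxyphenyl]ethanone
Conditions: BnBr (2.1 equiv), K2CO3, DMF, rt
Reagents that add atoms: benzyl bromide, BrCc1ccccc1
Why: Williamson alkylation; the para hydroxyl and one ortho hydroxyl react, while the last ortho hydroxyl is chelated to the ketone and stays free.

Step 9
Reactants: 15 4‑[2‑(benzyloxy)‑4‑(hydroxymethyl)phenoxy]‑3‑methoxybenzaldehyde; 17 1‑[2,4‑bis(benzyloxy)‑6‑hydroxyphenyl]ethanone
Product: 18 (E)‑1‑[2,4‑bis(benzyloxy)‑6‑hydroxyphenyl]‑3‑{4‑[2‑(benzyloxy)‑4‑(hydroxymethyl)phenoxy]‑3‑methoxyphenyl}prop‑2‑en‑1‑one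
Conditions: KOH (50% aq.), EtOH/THF, rt
Reagents that add atoms: none
Why: Claisen–Schmidt condensation of a non‑enolisable aryl aldehyde with a methyl ketone; E1cB dehydration gives the E‑enone, and the free benzylic alcohol is a spectator.

Step 10
Reactants: 18 (E)‑1‑[2,4‑bis(benzyloxy)‑6‑hydroxyphenyl]‑3‑{4‑[2‑(benzyloxy)‑4‑(hydroxymethyl)phenoxy]‑3‑methoxyphenyl}prop‑2‑en‑1‑one
Product: 19 3‑(benzyloxy)‑4‑{4‑[(E)‑3‑(2,4‑bis(benzyloxy)‑6‑hydroxyphenyl)‑3‑oxoprop‑1‑en‑1‑yl]‑2‑methoxyphenoxy}benzaldehyde
Conditions: MnO2 (activated, excess), CH2Cl2, rt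
Reagents that add atoms: none
Why: Selective oxidation of a benzylic alcohol by manganese dioxide; the chelated phenol and the enone are not attacked.

Step 11
Reactants: 20 2',6'‑dihydroxy‑4'‑methoxyacetophenone
Product: 21 1‑[2‑(benzyloxy)‑6‑hydroxy‑4‑methoxyphenyl]ethanone
Conditions: BnBr (1.05 equiv), K2CO3, acetone, reflux
Reagents that add atoms: benzyl bromide, BrCc1ccccc1
Why: Williamson mono‑alkylation of a symmetrical ketone; after the first benzylation the remaining hydroxyl is chelated to the carbonyl and is much less nucleophilic.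

Step 12
Reactants: 19 3‑(benzyloxy)‑4‑{4‑[(E)‑3‑(2,4‑bis(benzyloxy)‑6‑hydroxyphenyl)‑3‑oxoprop‑1‑en‑1‑yl]‑2‑methoxyphenoxy}benzaldehyde; 21 1‑[2‑(benzyloxy)‑6‑hydroxy‑4‑methoxyphenyl]ethanone
Product: 22 (E)‑1‑[2‑(benzyloxy)‑6‑hydroxy‑4‑methoxyphenyl]‑3‑[3‑(benzyloxy)‑4‑{4‑[(E)‑3‑(2,4‑bis(benzyloxy)‑6‑hydroxyphenyl)‑3‑oxoprop‑1‑en‑1‑yl]‑2‑methoxyphenoxy}phenyl]prop‑2‑en‑1‑one
Conditions: KOH (50% aq.), EtOH/THF, rt
Reagents that add atoms: none
Why: Second Claisen–Schmidt condensation; the chalcone already present sits as its phenoxide, which lowers its reactivity as a Michael acceptor and toward retro‑aldol cleavage at room temperature.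

Step 13
Reactants: 22 unsymmetrical bis‑chalcone (name as in step 12)
Product: 23 5‑(benzyloxy)‑2‑[3‑(benzyloxy)‑4‑{4‑[5,7‑bis(benzyloxy)‑4‑oxo‑4H‑chromen‑2‑yl]‑2‑methoxyphenoxy}phenyl]‑7‑methoxy‑4H‑chromen‑4‑one
Conditions: I2 (20 mol%), DMSO, 120 °C; aq. Na2S2O3
Reagents that add atoms: none
Why: Iodine‑catalysed oxidative cyclisation of 2'‑hydroxychalcones to flavones (oxa‑Michael closure, α‑iodination, loss of HI, DMSO as terminal oxidant); both pyranone rings form in one operation, as in known bis‑chalcone to biflavone conversions.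

Step 14
Reactants: 23 bis‑flavone (name as in step 13)
Product: 25 5‑(benzyloxy)‑2‑[3‑(benzyloxy)‑4‑{4‑[5,7‑bis(benzyloxy)‑3‑hydroxy‑4‑oxo‑4H‑chromen‑2‑yl]‑2‑methoxyphenoxy}phenyl]‑3‑hydroxy‑7‑methoxy‑4H‑chromen‑4‑one, via bis‑epoxide 24 (not isolated)
Conditions: DMDO (acetone solution, excess), CH2Cl2, 0 °C → rt; concentrate; then p‑TsOH·H2O (cat.), CH2Cl2, rt
Reagents that add atoms: dimethyldioxirane, CC1(C)OO1
Why: Dioxirane epoxidation of the flavone C2=C3 bond, then acid‑catalysed opening at C2 (oxocarbenium stabilised by O1 and the aryl group) and loss of H3 to give the 3‑hydroxyflavone. Both units react alike and the epoxide configuration is irrelevant.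

Step 15
Reactants: 25 bis‑flavonol tetrabenzyl ether (name as in step 14)
Product: 26 3,5‑dihydroxy‑2‑{3‑hydroxy‑4‑[2‑methoxy‑4‑(3,5,7‑trihydroxy‑4‑oxo‑4H‑chromen‑2‑yl)phenoxy]phenyl}‑7‑methoxy‑4H‑chromen‑4‑one (CNP0190193.0)
Conditions: H2 (1 atm), 10% Pd/C, THF/MeOH, rt
Reagents that add atoms: none
Why: Catalytic hydrogenolysis of four aryl benzyl ethers; the methyl ethers, the diaryl ether and the flavonol C2=C3 bond are expected to persist under these neutral conditions.

## Compound list

1 | 4‑bromo‑2‑methoxyphenol | COc1cc(Br)ccc1O | starting material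
2 | chloroacetone | CC(=O)CCl | starting material
3 | 1‑(4‑bromo‑2‑methoxyphenoxy)propan‑2‑one | CC(=O)COc1ccc(Br)cc1OC | intermediate
4 | diethyl oxalate | CCOC(=O)C(=O)OCC | starting material
5 | vinylmagnesium bromide | C=C[Mg]Br | starting material
6 | ethyl 2‑[(bromomagnesio)oxy]‑2‑ethoxybut‑3‑enoate (not isolated) | CCOC(=O)C(OCC)(O[Mg]Br)C=C | intermediate
7 | ethyl 2‑oxobut‑3‑enoate | C=CC(=O)C(=O)OCC | intermediate
8 | racemic ethyl 5‑(4‑bromo‑2‑methoxyphenoxy)‑2,6‑dioxoheptanoate (not isolated) | CCOC(=O)C(=O)CCC(Oc1ccc(Br)cc1OC)C(C)=O | intermediate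
9 | ethyl 4‑(4‑bromo‑2‑methoxyphenoxy)‑1‑hydroxy‑3‑oxocyclohexane‑1‑carboxylate, diastereomer mixture (not isolated) | CCOC(=O)C1(O)CC(=O)C(Oc2ccc(Br)cc2OC)CC1 | intermediate
10 | racemic ethyl 4‑(4‑bromo‑2‑methoxyphenoxy)‑3‑oxocyclohex‑1‑ene‑1‑carboxylate | CCOC(=O)C1=CC(=O)C(Oc2ccc(Br)cc2OC)CC1 | intermediate
11 | ethyl 4‑(4‑bromo‑2‑methoxyphenoxy)‑3‑hydroxybenzoate | CCOC(=O)c1ccc(Oc2ccc(Br)cc2OC)c(O)c1 | intermediate
12 | ethyl 3‑(benzyloxy)‑4‑(4‑bromo‑2‑methoxyphenoxy)benzoate | CCOC(=O)c1ccc(Oc2ccc(Br)cc2OC)c(OCc2ccccc2)c1 | intermediate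
13 | [3‑(benzyloxy)‑4‑(4‑bromo‑2‑methoxyphenoxy)phenyl]methanol | OCc1ccc(Oc2ccc(Br)cc2OC)c(OCc2ccccc2)c1 | intermediate
14 | lithium [3‑(benzyloxy)‑4‑(4‑lithio‑2‑methoxyphenoxy)phenyl]methanolate (not isolated) | [Li]OCc1ccc(Oc2ccc([Li])cc2OC)c(OCc2ccccc2)c1 | intermediate
15 | 4‑[2‑(benzyloxy)‑4‑(hydroxymethyl)phenoxy]‑3‑methoxybenzaldehyde | O=Cc1ccc(Oc2ccc(CO)cc2OCc2ccccc2)c(OC)c1 | intermediate
16 | 2',4',6'‑trihydroxyacetophenone | CC(=O)c1c(O)cc(O)cc1O | starting material
17 | 1‑[2,4‑bis(benzyloxy)‑6‑hydroxyphenyl]ethanone | CC(=O)c1c(O)cc(OCc2ccccc2)cc1OCc1ccccc1 | intermediate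
18 | (E)‑1‑[2,4‑bis(benzyloxy)‑6‑hydroxyphenyl]‑3‑{4‑[2‑(benzyloxy)‑4‑(hydroxymethyl)phenoxy]‑3‑methoxyphenyl}prop‑2‑en‑1‑one | O=C(/C=C/c1ccc(Oc2ccc(CO)cc2OCc2ccccc2)c(OC)c1)c1c(O)cc(OCc2ccccc2)cc1OCc1ccccc1 | intermediate
19 | 3‑(benzyloxy)‑4‑{4‑[(E)‑3‑(2,4‑bis(benzyloxy)‑6‑hydroxyphenyl)‑3‑oxoprop‑1‑en‑1‑yl]‑2‑methoxyphenoxy}benzaldehyde | O=Cc1ccc(Oc2ccc(/C=C/C(=O)c3c(O)cc(OCc4ccccc4)cc3OCc3ccccc3)cc2OC)c(OCc2ccccc2)c1 | intermediate
20 | 2',6'‑dihydroxy‑4'‑methoxyacetophenone | COc1cc(O)c(C(C)=O)c(O)c1 | starting material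
21 | 1‑[2‑(benzyloxy)‑6‑hydroxy‑4‑methoxyphenyl]ethanone | COc1cc(O)c(C(C)=O)c(OCc2ccccc2)c1 | intermediate
22 | unsymmetrical bis‑chalcone, (E,E) | COc1cc(O)c(C(=O)/C=C/c2ccc(Oc3ccc(/C=C/C(=O)c4c(O)cc(OCc5ccccc5)cc4OCc4ccccc4)cc3OC)c(OCc3ccccc3)c2)c(OCc2ccccc2)c1 | intermediate
23 | bis‑flavone, tetrabenzyl ether | COc1cc(OCc2ccccc2)c2c(=O)cc(-c3ccc(Oc4ccc(-c5cc(=O)c6c(OCc7ccccc7)cc(OCc7ccccc7)cc6o5)cc4OC)c(OCc4ccccc4)c3)oc2c1 | intermediate
24 | bis(2,3‑epoxide) of 23, diastereomer mixture (not isolated) | COc1cc(OCc2ccccc2)c2C(=O)C3OC3(c3ccc(Oc4ccc(C56OC5C(=O)c8c(OCc7ccccc7)cc(OCc7ccccc7)cc8O6)cc4OC)c(OCc4ccccc4)c3)Oc2c1 | intermediate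
25 | bis‑flavonol, tetrabenzyl ether | COc1cc(OCc2ccccc2)c2c(=O)c(O)c(-c3ccc(Oc4ccc(-c5oc6cc(OCc7ccccc7)cc(OCc7ccccc7)c6c(=O)c5O)cc4OC)c(OCc4ccccc4)c3)oc2c1 | intermediate
26 | CNP0190193.0 | COc1cc(O)c2c(=O)c(O)c(-c3ccc(Oc4ccc(-c5oc6cc(O)cc(O)c6c(=O)c5O)cc4OC)c(O)c3)oc2c1 | target

## Step count and risks

Total: 15 steps. Longest linear sequence: 12 steps (steps 1, 3, 4, 5, 6, 7, 9, 10, 12, 13, 14, 15).

**Step 3 (key step).** The first C–C bond may form on the methyl side of the ketone, which would lead to the 2‑aryloxy regioisomer, and the vinyl keto ester may polymerise before it is intercepted. Fallback: from 3, soft enolisation (TMSOTf, Et3N) gives the (Z)‑silyl enol ether F1 on the oxygen‑bearing side. A Mukaiyama–Michael addition of F1 to 7 (TiCl4, CH2Cl2, −78 °C) then gives 8, which is isolated and closed separately (pyrrolidine/AcOH, then p‑TsOH) to return to the route at 10.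

**Step 4.** Electrophilic iodination of the electron‑rich aryl ether ring, or stalling at a dienone stage, may compete with clean dehydrogenation. Fallback: from 10, conversion to the silyl dienol ether F2 (TMSOTf, Et3N) and oxidation with DDQ, with desilylation on work‑up, returns to the route at 11.

**Step 12.** The chalcone already present may undergo retro‑aldol exchange with the second ketone or conjugate addition of its enolate, scrambling the two halves. Fallback: from 19, the chalcone is first cyclised (I2, DMSO) to the flavone aldehyde F3. Condensation of F3 with 21 gives the flavone–chalcone F4, and a second iodine/DMSO cyclisation returns to the route at 23.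

**Step 13.** Hydrogen iodide formed in the flask may cleave the 5‑O‑benzyl ethers next to the carbonyl groups, and one of the two ring closures may stop at the flavanone. Fallback: from 22, base‑mediated closure (NaOAc, EtOH, reflux) gives the bis‑flavanone F5, which is dehydrogenated with DDQ in dioxane to return at 23.

**Step 14.** Epoxidation of the electron‑poor pyranone double bonds may be slow, so that the excess oxidant attacks benzylic C–H bonds or the flavonol once formed. Fallback: from 23, C3 lithiation (LiN(i‑Pr)2, THF, −78 °C) and trapping with B(OMe)3 gives the bis‑boronate F6 (not isolated), which is oxidised with H2O2/AcOH to return at 25.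

## Further compounds

F1 | step 3 | (Z)‑{[1‑(4‑bromo‑2‑methoxyphenoxy)prop‑1‑en‑2‑yl]oxy}trimethylsilane | C/C(O[Si](C)(C)C)=C/Oc1ccc(Br)cc1OC
F2 | step 4 | ethyl 4‑(4‑bromo‑2‑methoxyphenoxy)‑3‑(trimethylsilyloxy)cyclohexa‑1,3‑diene‑1‑carboxylate | CCOC(=O)C1=CC(O[Si](C)(C)C)=C(Oc2ccc(Br)cc2OC)CC1
F3 | step 12 | 3‑(benzyloxy)‑4‑{4‑[5,7‑bis(benzyloxy)‑4‑oxo‑4H‑chromen‑2‑yl]‑2‑methoxyphenoxy}benzaldehyde | O=Cc1ccc(Oc2ccc(-c3cc(=O)c4c(OCc5ccccc5)cc(OCc5ccccc5)cc4o3)cc2OC)c(OCc2ccccc2)c1
F4 | step 12 | (E)‑1‑[2‑(benzyloxy)‑6‑hydroxy‑4‑methoxyphenyl]‑3‑[3‑(benzyloxy)‑4‑{4‑[5,7‑bis(benzyloxy)‑4‑oxo‑4H‑chromen‑2‑yl]‑2‑methoxyphenoxy}phenyl]prop‑2‑en‑1‑one | COc1cc(O)c(C(=O)/C=C/c2ccc(Oc3ccc(-c4cc(=O)c5c(OCc6ccccc6)cc(OCc6ccccc6)cc5o4)cc3OC)c(OCc3ccccc3)c2)c(OCc2ccccc2)c1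
F5 | step 13 | bis‑flavanone corresponding to 23, diastereomer mixture | COc1cc(OCc2ccccc2)c2C(=O)CC(c3ccc(Oc4ccc(C5CC(=O)c6c(OCc7ccccc7)cc(OCc7ccccc7)cc6O5)cc4OC)c(OCc4ccccc4)c3)Oc2c1
F6 | step 14 | bis(3‑dimethoxyboryl) derivative of 23 | COc1cc(OCc2ccccc2)c2c(=O)c(B(OC)OC)c(-c3ccc(Oc4ccc(-c5oc6cc(OCc7ccccc7)cc(OCc7ccccc7)c6c(=O)c5B(OC)OC)cc4OC)c(OCc4ccccc4)c3)oc2c1
A1 | alternative 1 | phenacylidene triphenylphosphorane on ring A with the ortho phenol acylated by the ring B acid that carries benzylated unit 2 | COc1cc(OCc2ccccc2)c(C(=O)C=P(c2ccccc2)(c2ccccc2)c2ccccc2)c(OC(=O)c2ccc(Oc3ccc(-c4oc5cc(OCc6ccccc6)cc(OCc6ccccc6)c5c(=O)c4OCc4ccccc4)cc3OC)c(OCc3ccccc3)c2)c1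
A2 | alternative 1 | 5‑O‑benzyl‑7‑methoxyflavone of unit 1 joined to benzylated unit 2 | COc1cc(OCc2ccccc2)c2c(=O)cc(-c3ccc(Oc4ccc(-c5oc6cc(OCc7ccccc7)cc(OCc7ccccc7)c6c(=O)c5OCc5ccccc5)cc4OC)c(OCc4ccccc4)c3)oc2c1
A3 | alternative 2 | racemic 2,4‑bis(benzyloxy)‑6‑{1‑[4‑(2‑(benzyloxy)‑4‑bromophenoxy)‑3‑methoxyphenyl]‑2‑oxoethoxy}benzaldehyde | O=Cc1c(OCc2ccccc2)cc(OCc2ccccc2)cc1OC(C=O)c1ccc(Oc2ccc(Br)cc2OCc2ccccc2)c(OC)c1
A4 | alternative 2 | 5,7‑bis(benzyloxy)‑2‑[4‑(2‑(benzyloxy)‑4‑bromophenoxy)‑3‑methoxyphenyl]‑3‑hydroxychroman‑4‑one, configuration undefined | O=C1c2c(OCc3ccccc3)cc(OCc3ccccc3)cc2OC(c2ccc(Oc3ccc(Br)cc3OCc3ccccc3)c(OC)c2)C1O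
A5 | alternative 3 | 5‑(benzyloxy)‑6‑{3‑(benzyloxy)‑4‑[4‑(1,3‑dioxolan‑2‑yl)‑2‑methoxyphenoxy]phenyl}‑2‑(diazoacetyl)‑4H‑pyran‑4‑one | [N-]=[N+]=CC(=O)c1cc(=O)c(OCc2ccccc2)c(-c2ccc(Oc3ccc(C4OCCO4)cc3OC)c(OCc3ccccc3)c2)o1
A6 | alternative 3 | methoxyacetylene | COC#C
A7 | alternative 3 | 3‑O‑benzyl‑5‑hydroxy‑7‑methoxyflavone with the ring B diaryl ether and dioxolane | COc1cc(O)c2c(=O)c(OCc3ccccc3)c(-c3ccc(Oc4ccc(C5OCCO5)cc4OC)c(OCc4ccccc4)c3)oc2c1
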